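The 3-monosubstituted furan is disconnected at its C2–C3 and C4–C5 bonds. Furan C3 and C4 are the two carbons of a terminal alkyne on C1′, and O1, C2 and C5 are supplied by 4-phenyloxazole. One thermal Diels–Alder/retro-Diels–Alder operation on alkyne 24 should therefore close the oxidation-sensitive furan ring after the C11′/C12′ hydroxy-γ-lactone has been made from farnesol by alkene cleavage and epoxidation. Precursor 24 carries the whole C1′–C15′ chain: the (6′S) methyl ether, both E trisubstituted alkenes, the γ-lactone, a free C≡CH terminus, and the C11′ hydroxyl as a TBS ether so that it cannot translactonise at high temperature.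

Key step: step 19

Remarks on the chemistry:
- The chain is numbered from the furyl CH2 (C1′) to the lactone carbonyl (C15′). Steps 1–6 use farnesol numbering, where farnesol C1 = C6′, C6 = C11′, C7 = C12′ and C10 = C15′.
- The target SMILES corresponds to 6′S, 11′R, 12′S with both trisubstituted alkenes E, and the route is planned for exactly this isomer.
- Assumption: 5-(trimethylsilyl)pent-4-yn-1-ol (12) is taken as a commercial material; it is otherwise one step from pent-4-yn-1-ol.
- Compounds 3 and 4 are racemic at C10, which is excised in step 4.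

Step 1
Reactants: 1 (2E,6E)-farnesol
Product: 2 (2E,6E)-farnesyl acetate
Conditions: Ac2O, pyridine, DMAP (cat.), CH2Cl2, 0 °C to rt
Reagents that add atoms: acetic anhydride, CC(=O)OC(C)=O
Why: DMAP-catalysed O-acetylation of the primary allylic alcohol, which also deactivates the C2=C3 alkene towards the electrophilic oxidants of steps 2 and 6.

Step 2
Reactants: 2 (2E,6E)-farnesyl acetate
Product: 3 (2E,6E)-10-bromo-11-hydroxy-3,7,11-trimethyldodeca-2,6-dien-1-yl acetate (racemic at C10)
Conditions: NBS, THF/H2O, 0 °C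
Reagents that add atoms: N-bromosuccinimide, O=C1CCC(=O)N1Br; water, O
Why: van Tamelen-type bromohydrin formation, in which the coiled polyene in aqueous medium exposes the terminal isopropylidene alkene to bromonium formation and water opens the ion at the tertiary carbon.

Step 3
Reactants: 3 bromohydrin acetate
Product: 4 (2E,6E)-10,11-epoxy-3,7,11-trimethyldodeca-2,6-dien-1-yl acetate (racemic)
Conditions: DBU, THF, rt
Reagents that add atoms: none
Why: Intramolecular Williamson (SN2) ring closure of the bromohydrin with an aprotic amidine base, which spares the allylic acetate that methanolic carbonate would remove.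

Step 4
Reactants: 4 terminal epoxide
Product: 5 (2E,6E)-3,7-dimethyl-10-oxodeca-2,6-dien-1-yl acetate
Conditions: H5IO6, THF/H2O, 0 °C
Reagents that add atoms: none
Why: Acid-mediated hydrolysis of the epoxide to the 10,11-diol followed by periodate (Malaprade) glycol cleavage removes C11 as acetone and leaves the two remaining alkenes and the acetate untouched.

Step 5
Reactants: 5 aldehyde
Product: 6 (4E,8E)-10-acetoxy-4,8-dimethyldeca-4,8-dienoic acid
Conditions: NaClO2, NaH2PO4, 2-methylbut-2-ene, t-BuOH/H2O, rt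
Reagents that add atoms: sodium chlorite, [Na+].[O-]Cl=O
Why: Pinnick oxidation of the aldehyde, with 2-methylbut-2-ene scavenging hypochlorous acid so that the trisubstituted alkenes are not chlorinated.

Step 6
Reactants: 6 dienoic acid
Product: 8 (2E,6R)-6-hydroxy-3-methyl-6-[(2S)-2-methyl-5-oxooxolan-2-yl]hex-2-en-1-yl acetate, via epoxy acid 7 (not isolated)
Conditions: D-fructose-derived Shi ketone (1,2:4,5-di-O-isopropylidene-β-D-erythro-hexo-2,3-diulo-2,6-pyranose, 0.3 equiv), KHSO5 (as 2KHSO5·KHSO4·K2SO4), K2CO3, Bu4NHSO4, MeCN/CH2(OMe)2/aq. Na2B4O7 buffer, 0 °C; then aq. NaHSO4 to pH 3, CSA (cat.), CH2Cl2, rt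
Reagents that add atoms: potassium peroxymonosulfate, [K+].[O-]S(=O)(=O)OO
Why: Shi asymmetric epoxidation, in which the D-fructose-derived dioxirane attacks the electron-rich C6=C7 alkene of the carboxylate (the C2=C3 alkene is deactivated by the allylic acetate) through the spiro transition state to give the (6R,7R)-epoxide, and on acidification the carboxylic acid opens it 5-exo at the tertiary carbon with inversion, which sets C12′ as S and leaves the C11′ carbinol as R.

Step 7
Reactants: 8 hydroxy lactone acetate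
Product: 9 (2E,6R)-6-(tert-butyldimethylsilyloxy)-3-methyl-6-[(2S)-2-methyl-5-oxooxolan-2-yl]hex-2-en-1-yl acetate
Conditions: TBSOTf, 2,6-lutidine, CH2Cl2, −78 to 0 °C
Reagents that add atoms: tert-butyldimethylsilyl trifluoromethanesulfonate, CC(C)(C)[Si](C)(C)OS(=O)(=O)C(F)(F)F
Why: Silylation of the hindered secondary alcohol next to the quaternary centre with the reactive silyl triflate and a hindered pyridine base, conditions under which acetate and lactone are inert.

Step 8
Reactants: 9 silyl ether acetate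
Product: 10 (5S)-5-[(1R,4E)-1-(tert-butyldimethylsilyloxy)-6-hydroxy-4-methylhex-4-en-1-yl]-5-methyloxolan-2-one
Conditions: K2CO3 (0.2 equiv), MeOH, 0 °C
Reagents that add atoms: none
Why: Base-catalysed transesterification (methanolysis) removes the unhindered primary allylic acetate far faster than the γ,γ-disubstituted γ-lactone can open, and any transiently opened hydroxy ester should reclose through its tertiary alkoxide.

Step 9
Reactants: 10 allylic alcohol
Product: 11 (2E,6R)-6-(tert-butyldimethylsilyloxy)-3-methyl-6-[(2S)-2-methyl-5-oxooxolan-2-yl]hex-2-enal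
Conditions: MnO2, CH2Cl2, rt
Reagents that add atoms: none
Why: Chemoselective allylic alcohol oxidation with activated MnO2 gives the E enal without affecting the silyl ether, the lactone or the alkene geometry.

Step 10
Reactants: 12 5-(trimethylsilyl)pent-4-yn-1-ol; 13 ethyl 2-(triphenylphosphoranylidene)propanoate
Product: 15 ethyl (2E)-2-methyl-7-(trimethylsilyl)hept-2-en-6-ynoate, via aldehyde 14 (not isolated)
Conditions: (COCl)2, DMSO, CH2Cl2, −78 °C; Et3N; then 13, −78 °C to rt
Reagents that add atoms: none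
Why: One-pot Swern oxidation and Wittig olefination, in which the stabilised α-methyl ylide reacts with the unhindered aldehyde under thermodynamic control to give the E trisubstituted enoate.

Step 11
Reactants: 15 enoate
Product: 16 (2E)-2-methyl-7-(trimethylsilyl)hept-2-en-6-yn-1-ol
Conditions: i-Bu2AlH, CH2Cl2, −78 °C; aq. KNaC4H4O6
Reagents that add atoms: none
Why: 1,2-Reduction of the α,β-unsaturated ester by the aluminium hydride gives the allylic alcohol, and the silylalkyne is not hydroaluminated at −78 °C.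

Step 12
Reactants: 16 allylic alcohol
Product: 18 [(5E)-7-chloro-6-methylhept-5-en-1-yn-1-yl]trimethylsilane, via mesylate 17 (not isolated)
Conditions: MsCl, LiCl, 2,4,6-collidine, DMF, 0 °C
Reagents that add atoms: lithium chloride, [Li+].[Cl-]
Why: Collington–Meyers chlorination, in which the mesylate formed in the flask is displaced by chloride in an SN2 reaction at the primary carbon without allylic transposition or loss of E geometry.

Step 13
Reactants: 18 allylic chloride; 11 lactone enal
Product: 20 (5S)-5-[(1R,4E,6RS,8E)-1-(tert-butyldimethylsilyloxy)-6-hydroxy-4,8-dimethyl-13-(trimethylsilyl)trideca-4,8-dien-12-yn-1-yl]-5-methyloxolan-2-one (C6 epimer mixture), via allylbarium chloride 19 (not isolated)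
Conditions: BaI2, LiC12H10 (lithium biphenylide), THF, rt; 18 (2 equiv), −78 °C; then 11, −78 °C; aq. NH4Cl
Reagents that add atoms: none
Why: Yamamoto allylbarium addition, in which the allylic barium reagent made at −78 °C from the chloride and activated zerovalent barium keeps its E geometry and attacks the aldehyde 1,2 through its unsubstituted α-carbon (C5′) much faster than it attacks the lactone, giving the linear C5′–C6′ bond with C6′ as an epimer mixture that step 14 levels and step 15 sets.

Step 14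
Reactants: 20 carbinol mixture
Product: 21 (5S)-5-[(1R,4E,8E)-1-(tert-butyldimethylsilyloxy)-4,8-dimethyl-6-oxo-13-(trimethylsilyl)trideca-4,8-dien-12-yn-1-yl]-5-methyloxolan-2-one
Conditions: Dess–Martin periodinane, NaHCO3, CH2Cl2, 0 °C
Reagents that add atoms: none
Why: Dess–Martin oxidation under buffered, non-enolising conditions converts both epimers into one enone and should keep the C3′=C4′ alkene out of conjugation.

Step 15
Reactants: 21 enone
Product: 22 (5S)-5-[(1R,4E,6S,8E)-1-(tert-butyldimethylsilyloxy)-6-hydroxy-4,8-dimethyl-13-(trimethylsilyl)trideca-4,8-dien-12-yn-1-yl]-5-methyloxolan-2-one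
Conditions: (R)-2-methyl-CBS-oxazaborolidine (0.2 equiv), catecholborane, toluene, −78 °C
Reagents that add atoms: none
Why: Corey–Bakshi–Shibata reduction, in which the alkenyl group acts as the larger ketone substituent so that the (R)-oxazaborolidine directs hydride to the face giving the (6′S) allylic alcohol under reagent control, while catecholborane at −78 °C spares the lactone, the alkenes and the silylalkyne.

Step 16
Reactants: 22 (6′S) allylic alcohol
Product: 23 (5S)-5-[(1R,4E,6S,8E)-1-(tert-butyldimethylsilyloxy)-6-methoxy-4,8-dimethyl-13-(trimethylsilyl)trideca-4,8-dien-12-yn-1-yl]-5-methyloxolan-2-one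
Conditions: Me3OBF4, 1,8-bis(dimethylamino)naphthalene, 4 Å MS, CH2Cl2, 0 °C to rt
Reagents that add atoms: trimethyloxonium tetrafluoroborate, C[O+](C)C.F[B-](F)(F)F
Why: O-Methylation with Meerwein's salt and a non-nucleophilic proton scavenger forms no alkoxide, so the lactone is not attacked, and the C6′–O bond is never broken, so the configuration is retained.

Step 17
Reactants: 23 silylalkyne
Product: 24 (5S)-5-[(1R,4E,6S,8E)-1-(tert-butyldimethylsilyloxy)-6-methoxy-4,8-dimethyltrideca-4,8-dien-12-yn-1-yl]-5-methyloxolan-2-one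
Conditions: K2CO3, MeOH, 0 °C to rt
Reagents that add atoms: none
Why: Base-catalysed methanolytic protodesilylation cleaves the alkynyl C–Si bond selectively, because the hindered secondary TBS ether and the γ,γ-disubstituted lactone resist these mild conditions.

Step 18
Reactants: 25 2-bromoacetophenone
Product: 26 4-phenyloxazole
Conditions: HCONH2 (neat, excess), 110 °C
Reagents that add atoms: formamide, NC=O
Why: Bredereck oxazole synthesis, in which formamide is O-alkylated by the α-bromoketone and its nitrogen then condenses with the ketone, so the aryl group ends up on C4.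

Step 19
Reactants: 24 terminal alkyne; 26 4-phenyloxazole
Product: 28 (5S)-5-[(1R,4E,6S,8E)-1-(tert-butyldimethylsilyloxy)-11-(furan-3-yl)-6-methoxy-4,8-dimethylundeca-4,8-dien-1-yl]-5-methyloxolan-2-one, via bicyclic cycloadduct 27 (not isolated)
Conditions: 26 (5 equiv), BHT (cat.), 1,2-dichlorobenzene, argon, sealed tube, 210–220 °C
Reagents that add atoms: none
Why: The oxazole reacts as a 2-azadiene whose C2 and C5 add suprafacially across the C≡C bond in a thermal [4+2] cycloaddition to give the 7-oxa-2-azabicyclo[2.2.1]hepta-2,5-diene 27, which fragments by retro-[4+2] loss of benzonitrile (N3 with C4–Ph) and so aromatises. The closest known reaction type is the oxazole–alkyne Diels–Alder/retro-Diels–Alder furan synthesis, which for unactivated alkynes needs temperatures above 200 °C. The furan ring is closed in cycloaddition mode by two intermolecular C–C bonds, alkyne carbon to oxazole C2 and alkyne carbon to oxazole C5 (furan C2–C3 and C4–C5), with the ring oxygen and both α-carbons coming from the oxazole. No stereocentre is created in the product, since the bridgehead centres of 27 are transient, and the centres at C6′, C11′ and C12′ take no part. The single selectivity demand is that the oxazole engage the alkyne and not the two trisubstituted C=C bonds, which are hindered, unactivated 2π partners whose adducts could not aromatise, whereas orientation is immaterial because either regioisomeric adduct collapses to the same 3-alkylfuran. The lactone, methyl ether and silyl ether have no pathway under neutral, oxygen-free thermolysis, and the silyl group on the C11′ oxygen blocks lactone migration.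

Step 20
Reactants: 28 silyl-protected furan
Product: 29 (5S)-5-[(1R,4E,6S,8E)-11-(furan-3-yl)-1-hydroxy-6-methoxy-4,8-dimethylundeca-4,8-dien-1-yl]-5-methyloxolan-2-one (CNP0306177.2)
Conditions: HF·pyridine, pyridine, THF, 0 °C to rt
Reagents that add atoms: none
Why: Fluoride-mediated Si–O cleavage under pyridine-buffered conditions avoids the free alkoxide that could translactonise, is mild enough for the furan and the allylic methyl ether, and touches no stereocentre.

Compound list
1 | (2E,6E)-farnesol | CC(C)=CCC/C(C)=C/CC/C(C)=C/CO | starting material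
2 | (2E,6E)-farnesyl acetate | CC(C)=CCC/C(C)=C/CC/C(C)=C/COC(C)=O | intermediate
3 | (2E,6E)-10-bromo-11-hydroxy-3,7,11-trimethyldodeca-2,6-dien-1-yl acetate (racemic at C10) | CC(C)(O)C(Br)CC/C(C)=C/CC/C(C)=C/COC(C)=O | intermediate
4 | (2E,6E)-10,11-epoxy-3,7,11-trimethyldodeca-2,6-dien-1-yl acetate (racemic) | CC1(C)OC1CC/C(C)=C/CC/C(C)=C/COC(C)=O | intermediate
5 | (2E,6E)-3,7-dimethyl-10-oxodeca-2,6-dien-1-yl acetate | O=CCC/C(C)=C/CC/C(C)=C/COC(C)=O | intermediate
6 | (4E,8E)-10-acetoxy-4,8-dimethyldeca-4,8-dienoic acid | OC(=O)CC/C(C)=C/CC/C(C)=C/COC(C)=O | intermediate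
7 | 3-[(2R,3R)-3-[(3E)-5-acetoxy-3-methylpent-3-en-1-yl]-2-methyloxiran-2-yl]propanoic acid | OC(=O)CC[C@@]1(C)O[C@@H]1CC/C(C)=C/COC(C)=O | intermediate (not isolated)
8 | (2E,6R)-6-hydroxy-3-methyl-6-[(2S)-2-methyl-5-oxooxolan-2-yl]hex-2-en-1-yl acetate | CC(=O)OC/C=C(\C)CC[C@@H](O)[C@]1(C)CCC(=O)O1 | intermediate
9 | (2E,6R)-6-(tert-butyldimethylsilyloxy)-3-methyl-6-[(2S)-2-methyl-5-oxooxolan-2-yl]hex-2-en-1-yl acetate | CC(=O)OC/C=C(\C)CC[C@@H](O[Si](C)(C)C(C)(C)C)[C@]1(C)CCC(=O)O1 | intermediate
10 | (5S)-5-[(1R,4E)-1-(tert-butyldimethylsilyloxy)-6-hydroxy-4-methylhex-4-en-1-yl]-5-methyloxolan-2-one | OC/C=C(\C)CC[C@@H](O[Si](C)(C)C(C)(C)C)[C@]1(C)CCC(=O)O1 | intermediate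
11 | (2E,6R)-6-(tert-butyldimethylsilyloxy)-3-methyl-6-[(2S)-2-methyl-5-oxooxolan-2-yl]hex-2-enal | O=C/C=C(\C)CC[C@@H](O[Si](C)(C)C(C)(C)C)[C@]1(C)CCC(=O)O1 | intermediate
12 | 5-(trimethylsilyl)pent-4-yn-1-ol | C[Si](C)(C)C#CCCCO | starting material
13 | ethyl 2-(triphenylphosphoranylidene)propanoate | CCOC(=O)C(C)=P(c1ccccc1)(c1ccccc1)c1ccccc1 | starting material
14 | 5-(trimethylsilyl)pent-4-ynal | C[Si](C)(C)C#CCCC=O | intermediate (not isolated)
15 | ethyl (2E)-2-methyl-7-(trimethylsilyl)hept-2-en-6-ynoate | CCOC(=O)/C(C)=C/CCC#C[Si](C)(C)C | intermediate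
16 | (2E)-2-methyl-7-(trimethylsilyl)hept-2-en-6-yn-1-ol | C[Si](C)(C)C#CCC/C=C(\C)CO | intermediate
17 | (2E)-2-methyl-7-(trimethylsilyl)hept-2-en-6-yn-1-yl methanesulfonate | C[Si](C)(C)C#CCC/C=C(\C)COS(C)(=O)=O | intermediate (not isolated)
18 | [(5E)-7-chloro-6-methylhept-5-en-1-yn-1-yl]trimethylsilane | C[Si](C)(C)C#CCC/C=C(\C)CCl | intermediate
19 | [(2E)-2-methyl-7-(trimethylsilyl)hept-2-en-6-yn-1-yl]barium chloride | C[Si](C)(C)C#CCC/C=C(\C)C[Ba]Cl | intermediate (not isolated)
20 | (5S)-5-[(1R,4E,6RS,8E)-1-(tert-butyldimethylsilyloxy)-6-hydroxy-4,8-dimethyl-13-(trimethylsilyl)trideca-4,8-dien-12-yn-1-yl]-5-methyloxolan-2-one (C6 epimer mixture) | C[Si](C)(C)C#CCC/C=C(\C)CC(O)/C=C(\C)CC[C@@H](O[Si](C)(C)C(C)(C)C)[C@]1(C)CCC(=O)O1 | intermediate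
21 | (5S)-5-[(1R,4E,8E)-1-(tert-butyldimethylsilyloxy)-4,8-dimethyl-6-oxo-13-(trimethylsilyl)trideca-4,8-dien-12-yn-1-yl]-5-methyloxolan-2-one | C[Si](C)(C)C#CCC/C=C(\C)CC(=O)/C=C(\C)CC[C@@H](O[Si](C)(C)C(C)(C)C)[C@]1(C)CCC(=O)O1 | intermediate
22 | (5S)-5-[(1R,4E,6S,8E)-1-(tert-butyldimethylsilyloxy)-6-hydroxy-4,8-dimethyl-13-(trimethylsilyl)trideca-4,8-dien-12-yn-1-yl]-5-methyloxolan-2-one | O[C@H](/C=C(\C)CC[C@@H](O[Si](C)(C)C(C)(C)C)[C@]1(C)CCC(=O)O1)C/C(C)=C/CCC#C[Si](C)(C)C | intermediate
23 | (5S)-5-[(1R,4E,6S,8E)-1-(tert-butyldimethylsilyloxy)-6-methoxy-4,8-dimethyl-13-(trimethylsilyl)trideca-4,8-dien-12-yn-1-yl]-5-methyloxolan-2-one | CO[C@H](/C=C(\C)CC[C@@H](O[Si](C)(C)C(C)(C)C)[C@]1(C)CCC(=O)O1)C/C(C)=C/CCC#C[Si](C)(C)C | intermediate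
24 | (5S)-5-[(1R,4E,6S,8E)-1-(tert-butyldimethylsilyloxy)-6-methoxy-4,8-dimethyltrideca-4,8-dien-12-yn-1-yl]-5-methyloxolan-2-one | CO[C@H](/C=C(\C)CC[C@@H](O[Si](C)(C)C(C)(C)C)[C@]1(C)CCC(=O)O1)C/C(C)=C/CCC#C | intermediate
25 | 2-bromoacetophenone | O=C(CBr)c1ccccc1 | starting material
26 | 4-phenyloxazole | c1ccc(-c2cocn2)cc1 | intermediate
27 | (5S)-5-[(1R,4E,6S,8E)-1-(tert-butyldimethylsilyloxy)-6-methoxy-4,8-dimethyl-11-(3-phenyl-7-oxa-2-azabicyclo[2.2.1]hepta-2,5-dien-5-yl)undeca-4,8-dien-1-yl]-5-methyloxolan-2-one (mixture with the 6-yl regioisomer and bridgehead epimers; one isomer drawn) | CO[C@H](/C=C(\C)CC[C@@H](O[Si](C)(C)C(C)(C)C)[C@]1(C)CCC(=O)O1)C/C(C)=C/CCC2=CC3OC2C(c2ccccc2)=N3 | intermediate (not isolated)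
28 | (5S)-5-[(1R,4E,6S,8E)-1-(tert-butyldimethylsilyloxy)-11-(furan-3-yl)-6-methoxy-4,8-dimethylundeca-4,8-dien-1-yl]-5-methyloxolan-2-one | CO[C@H](/C=C(\C)CC[C@@H](O[Si](C)(C)C(C)(C)C)[C@]1(C)CCC(=O)O1)C/C(C)=C/CCc1ccoc1 | intermediate
29 | (5S)-5-[(1R,4E,6S,8E)-11-(furan-3-yl)-1-hydroxy-6-methoxy-4,8-dimethylundeca-4,8-dien-1-yl]-5-methyloxolan-2-one | CO[C@H](/C=C(\C)CC[C@@H](O)[C@]1(C)CCC(=O)O1)C/C(C)=C/CCc1ccoc1 | target

Total step count: 20. Longest linear sequence: 16 steps (steps 1–9, 13–17, 19 and 20, from farnesol).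

Steps most likely to fail

1. Step 19 (oxazole cycloaddition). The unactivated alkyne may add too slowly at temperatures the substrate survives. Competing processes are a [3,3] shift of the 3-methoxy-1,5-diene (C3′=C4′–C5′–C6′–C7′=C8′), thermal loss of methanol from the allylic ether, and oligomerisation of alkyne and oxazole. The fallback gives up late ring construction and brings the furan in ready-made with the C1′–C5′ fragment. This is possible because every oxidation the furan cannot survive is already finished in enal 11. It sets out from enal 11 and ylide 13, with commercial 3-bromofuran, and comes back at 28.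
   - Bromine–lithium exchange on 3-bromofuran (n-BuLi, THF, −78 °C) should give 3-furyllithium F1, which opens oxetane with BF3·OEt2 to give 3-(furan-3-yl)propan-1-ol F2.
   - Swern oxidation to 3-(furan-3-yl)propanal F3 and Wittig reaction with 13 should give ethyl (2E)-5-(furan-3-yl)-2-methylpent-2-enoate F4.
   - i-Bu2AlH reduction should give (2E)-5-(furan-3-yl)-2-methylpent-2-en-1-ol F5.
   - MsCl/LiCl/collidine should give, through (2E)-5-(furan-3-yl)-2-methylpent-2-en-1-yl methanesulfonate F6, 3-[(3E)-5-chloro-4-methylpent-3-en-1-yl]furan F7.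
   - Activated barium at −78 °C should give [(2E)-5-(furan-3-yl)-2-methylpent-2-en-1-yl]barium chloride F8, which adds to 11 to give the furyl carbinol F9 (C6 epimers).
   - Dess–Martin oxidation should give the furyl enone F10, CBS reduction as in step 15 the (6S) furyl alcohol F11, and methylation as in step 16 compound 28.

2. Step 13 (allylbarium union). Generation of the organobarium may be incomplete or accompanied by Wurtz-type homocoupling of the chloride. The reagent may also attack through its γ-carbon to give the branched carbinol, or add to the lactone. The fallback replaces the allyl metal by a sulfone-stabilised allyl anion, which reacts at the sulfonyl-bearing carbon. It sets out from chloride 18 and enal 11 and comes back at enone 21.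
   - PhSO2Na in DMF should convert 18 into [(5E)-7-(benzenesulfonyl)-6-methylhept-5-en-1-yn-1-yl]trimethylsilane F12.
   - n-BuLi (THF, −78 °C) should give the α-lithio sulfone F13, which adds to 11 to give the β-hydroxy sulfone F14 (diastereomer mixture).
   - Dess–Martin oxidation should give the β-keto sulfone F15, and SmI2 (divalent samarium) in THF/MeOH at −78 °C should cleave the C–S bond to give 21.

3. Step 15 (CBS reduction). The catalyst may discriminate poorly between the alkenyl flank and the allylic methylene flank of the ketone. The C3′=C4′ alkene may also drift into conjugation while the skipped enone is handled. The fallback bypasses the ketone by a Sharpless kinetic resolution of the carbinol mixture. It sets out from 20 and comes back at 22.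
   - Conditions would be Ti(OiPr)4, D-(−)-diisopropyl tartrate, t-BuOOH, 4 Å MS, CH2Cl2, −20 °C, run past half conversion.
   - The (6′R) epimer should be epoxidised faster to the epoxy alcohol (5S)-5-[(1R)-1-(tert-butyldimethylsilyloxy)-3-[(2R,3R)-3-[(1R,3E)-1-hydroxy-3-methyl-8-(trimethylsilyl)oct-3-en-7-yn-1-yl]-2-methyloxiran-2-yl]propyl]-5-methyloxolan-2-one F16, and the (6′S) epimer 22 should be recovered.
   - The cost is at most half of the material, and the methyl group cis to the carbinol is expected to lower the rate difference.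

Further compounds
F1 | step 19 | 3-furyllithium | [Li]c1ccoc1
F2 | step 19 | 3-(furan-3-yl)propan-1-ol | OCCCc1ccoc1
F3 | step 19 | 3-(furan-3-yl)propanal | O=CCCc1ccoc1
F4 | step 19 | ethyl (2E)-5-(furan-3-yl)-2-methylpent-2-enoate | CCOC(=O)/C(C)=C/CCc1ccoc1
F5 | step 19 | (2E)-5-(furan-3-yl)-2-methylpent-2-en-1-ol | OC/C(C)=C/CCc1ccoc1
F6 | step 19 | (2E)-5-(furan-3-yl)-2-methylpent-2-en-1-yl methanesulfonate | CS(=O)(=O)OC/C(C)=C/CCc1ccoc1
F7 | step 19 | 3-[(3E)-5-chloro-4-methylpent-3-en-1-yl]furan | ClC/C(C)=C/CCc1ccoc1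
F8 | step 19 | [(2E)-5-(furan-3-yl)-2-methylpent-2-en-1-yl]barium chloride | Cl[Ba]C/C(C)=C/CCc1ccoc1
F9 | step 19 | (5S)-5-[(1R,4E,6RS,8E)-1-(tert-butyldimethylsilyloxy)-11-(furan-3-yl)-6-hydroxy-4,8-dimethylundeca-4,8-dien-1-yl]-5-methyloxolan-2-one | OC(/C=C(\C)CC[C@@H](O[Si](C)(C)C(C)(C)C)[C@]1(C)CCC(=O)O1)C/C(C)=C/CCc1ccoc1
F10 | step 19 | (5S)-5-[(1R,4E,8E)-1-(tert-butyldimethylsilyloxy)-11-(furan-3-yl)-4,8-dimethyl-6-oxoundeca-4,8-dien-1-yl]-5-methyloxolan-2-one | O=C(/C=C(\C)CC[C@@H](O[Si](C)(C)C(C)(C)C)[C@]1(C)CCC(=O)O1)C/C(C)=C/CCc1ccoc1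
F11 | step 19 | (5S)-5-[(1R,4E,6S,8E)-1-(tert-butyldimethylsilyloxy)-11-(furan-3-yl)-6-hydroxy-4,8-dimethylundeca-4,8-dien-1-yl]-5-methyloxolan-2-one | O[C@H](/C=C(\C)CC[C@@H](O[Si](C)(C)C(C)(C)C)[C@]1(C)CCC(=O)O1)C/C(C)=C/CCc1ccoc1
F12 | step 13 | [(5E)-7-(benzenesulfonyl)-6-methylhept-5-en-1-yn-1-yl]trimethylsilane | C[Si](C)(C)C#CCC/C=C(\C)CS(=O)(=O)c1ccccc1
F13 | step 13 | [(2E)-1-(benzenesulfonyl)-2-methyl-7-(trimethylsilyl)hept-2-en-6-yn-1-yl]lithium | C[Si](C)(C)C#CCC/C=C(\C)C([Li])S(=O)(=O)c1ccccc1
F14 | step 13 | (5S)-5-[(1R,4E,8E)-7-(benzenesulfonyl)-1-(tert-butyldimethylsilyloxy)-6-hydroxy-4,8-dimethyl-13-(trimethylsilyl)trideca-4,8-dien-12-yn-1-yl]-5-methyloxolan-2-one (mixture at C6 and C7) | C[Si](C)(C)C#CCC/C=C(\C)C(S(=O)(=O)c1ccccc1)C(O)/C=C(\C)CC[C@@H](O[Si](C)(C)C(C)(C)C)[C@]1(C)CCC(=O)O1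
F15 | step 13 | (5S)-5-[(1R,4E,8E)-7-(benzenesulfonyl)-1-(tert-butyldimethylsilyloxy)-4,8-dimethyl-6-oxo-13-(trimethylsilyl)trideca-4,8-dien-12-yn-1-yl]-5-methyloxolan-2-one (mixture at C7) | C[Si](C)(C)C#CCC/C=C(\C)C(S(=O)(=O)c1ccccc1)C(=O)/C=C(\C)CC[C@@H](O[Si](C)(C)C(C)(C)C)[C@]1(C)CCC(=O)O1
F16 | step 15 | (5S)-5-[(1R)-1-(tert-butyldimethylsilyloxy)-3-[(2R,3R)-3-[(1R,3E)-1-hydroxy-3-methyl-8-(trimethylsilyl)oct-3-en-7-yn-1-yl]-2-methyloxiran-2-yl]propyl]-5-methyloxolan-2-one | O[C@H](C/C(C)=C/CCC#C[Si](C)(C)C)[C@H]1O[C@]1(C)CC[C@@H](O[Si](C)(C)C(C)(C)C)[C@]2(C)CCC(=O)O2
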